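**Remark on the chemistry.** Ring positions are numbered as in the target throughout. Ring B: C1 carboxyl carbon, C2 OH, C3 CHO, C4 OH, C5 depside oxygen, C6 CH3. Ring A: C1 acyl carbon, C2 OH, C3 CHO, C4 OCH3, C6 CH3. Compounds 1, 4 and 13 are taken as commercial.

## The problem

The target (20) is a depside: two benzene rings joined only by an ester between the acyl carbon C1 of ring A and the C5 oxygen of ring B. It has no stereocentre, so nothing has to be set or relayed; every difficulty is one of regiochemistry on two crowded arenes and of chemoselectivity among similar oxygens. Ring B is hexasubstituted and carries three oxygens, of which only the one at C5 may be acylated and the one at C4 must be told apart from its neighbour. Ring A is the easier half, a 3-formylated, 4-O-methylated orsellinic acid. The fragile elements are: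
- the two salicylaldehyde formyl groups;
- the doubly flanked aryl ester, which hydroxide and alkoxide open or transacylate;
- the 2,4-dihydroxybenzoic acid of ring B, which decarboxylates in warm acid;
- the ring A methyl ether beside a formyl group, which Lewis acids can cleave;
- every hydroquinone on the way, which air oxidises.

The feature that is exploited is the oxygen pattern of ring B: oxygens para to each other at C2 and C5, a third oxygen at C4, carbon substituents at C1 and C6, and C3 as the one position that can stay CH until late. This is the pattern produced when a squarate-derived 3-alkoxy-4-hydroxy-4-alkenylcyclobutenone opens and recloses thermally.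

## Retrosynthesis

**20 to 19.** The last operation should cut only oxygen–alkyl bonds. In 19 the ring A C2 oxygen is a benzyl ether, the ring B C4 oxygen an isopropyl ether and the ring B acid a tert-butyl ester. All three alkyl groups leave as stabilised cations under BCl3, whereas the methyl ether and the depside ester do not. This favours one Lewis acid operation over a saponification, which the depside would not survive, or a longer sequence of orthogonal removals. The forward step must discriminate benzylic, secondary and tertiary C–O bonds from the methyl C–O bond.

**19 to 12 and 18.** Cutting the depside C(=O)–O bond gives two halves of similar size, each already carrying its formyl group. Formylating after the union would instead have to address a ring A with two free positions. In 12 the C2 hydroxyl is held between the ester and the formyl group by hydrogen bonds, so the C5 hydroxyl is the only ordinary phenol. Acid chloride 18, made in the flask from acid 17, is preferred to an acid-promoted condensation because 12 carries an acid-labile ester. The forward step must find the C5 hydroxyl and overcome the crowding of both partners.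

**12 to 11.** The C3–CHO bond is cut next. In hydroquinone 11, C3 is the only ring CH and lies ortho to the C2 hydroxyl, so a phenoxide-directed ortho-formylation has no regiochemical choice. Formylating before the acylation sharpens the C5 selectivity of the next step and keeps the depside away from amine and methoxide. The forward step must tolerate the tert-butyl ester and the isopropyl ether, which rules out TiCl4, and must exclude air.

**11 to 8.** Ring B is disconnected at C1–C2 by retro-6π electrocyclization to dienylketene 9 (through dienone 10), and 9 is folded back by retro-4π closure into cyclobutenone 8. The obvious neighbour is oxidation of an orsellinate at C5 followed by sorting three hydroxyls. Against that, this cut delivers the para oxygens at C2 and C5, a distinct alkoxy group at C4, the C6 methyl and the C1 ester in one redox-neutral step without any regiochemical decision. Precursor 8 is a four-membered ring with one carbinol centre (racemic, later erased) and a trisubstituted enoate. The forward step needs outward rotation of the hydroxyl and an E enoate.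

**8 to 3 and 7.** The bond between the carbinol carbon and C3 of the butenoate is cut, which corresponds to 1,2-addition of alkenylmagnesium 7 to the ketone-like carbonyl of semisquarate 3. Reagent 7 comes from iodide 6 by halogen–magnesium exchange. The forward step must keep the E geometry, spare the ester and choose the carbonyl beside the alkoxy carbon.

**3 to 1; 6 to 5 to 4.** Semisquarate 3 comes from diisopropyl squarate 1 by cutting one C–O bond and adding one hydride. Iodide 6 comes from stannane 5 by tin–iodine exchange, and 5 from ynoate 4 by syn addition of tin and hydrogen, which fixes the E geometry. Direct hydroiodination of 4 would give the other isomer, which is why the tin route is taken.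

**17 to 16 to 15 to 14 to 13.** Acid 17 is traced back through its methyl ester 16 and phenol 15 to methyl ether 14 and methyl orsellinate 13. The cuts are the benzyl C–O bond, the C3–CHO bond and the methyl C–O bond. Methylating before formylating leaves the chelated C2 hydroxyl as the only phenol and as the director of the formylation.

## Roads not taken

**Alternative 1:** The cut is at both aryl–CHO bonds of the assembled depside. In the forward direction benzyl 2,4-dihydroxy-5-[(2-hydroxy-4-methoxy-6-methylbenzoyl)oxy]-6-methylbenzoate A2 would be treated with Cl2CHOMe and TiCl4 to formylate both rings and give the target's benzyl ester A1. Hydrogenolysis over Pd/C would then give 20.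
- Merits: the most convergent endgame; both aldehydes are introduced in one operation and never carried; the benzyl ester leaves under the mildest conditions a depside acid can have; the ring A half is simply the acid of 14.
- Weak points: ring A of A2 has two free positions (C3 and C5), so an isomer would form on fully elaborated material. TiCl4 and HCl act on a depside whose ring B is a polyhydroxybenzoate. The ring B problem is moved, not solved: A2 requires benzyl 2,4,5-trihydroxy-6-methylbenzoate A3, whose C5 oxygen must be put in by oxidising an orsellinate, which is very oxidation-prone and must be acylated at one of three hydroxyls.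
- Comparison: if A3 were at hand this road would be shorter than the twelve steps proposed here, and its final deprotection is gentler than BCl3. The chosen plan offers in return three ring B oxygens that are differentiated from the start, a ring A formylation done early on a cheap intermediate, and a late formylation only at a ring with a single free position.

**Alternative 2:** Ring B is cut at C1–C6 and C2–C3 into tert-butyl methyl malonate A6 and 3-(benzyloxy)pent-3-en-2-one A5. In the forward direction the malonate anion adds to A5, the methyl ketone enolate closes onto the methyl ester, and tert-butyl 5-(benzyloxy)-6-methyl-2,4-dioxocyclohexane-1-carboxylate A4 results, to be aromatised later.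
- Merits: cheap, scalable enolate chemistry; no tin, no low-temperature organomagnesium, no thermolysis; the C5 oxygen and C6 methyl arrive with A5; the stereocentres of A4 do not matter.
- Weak points: A4 is two hydrogens short of an arene. Dehydrogenation of such diones classically passes through ring halogenation, which falls on C3, the position reserved for the formyl group, and then needs a reductive clean-up that conflicts with the benzyl ether. A5 is a β-substituted α-alkoxy enone, a poor Michael acceptor that must itself be made. After aromatisation the C2 and C4 hydroxyls are both free, so the selectivity problem of alternative 1 returns.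
- Comparison: in raw-material cost and scalability this road is better, and the step count to a formylated ring B phenol is about the same. The chosen plan offers in return an aromatisation contained in the ring-forming step itself and a C4 oxygen already distinct from the C5 oxygen.

**Alternative 3:** Ring A is cut at C1–C2 and C5–C6, a retro-Diels–Alder to the Brassard diene 1,3-dimethoxy-1-(trimethylsilyloxy)buta-1,3-diene A8 and benzyl 2,4-bis(benzyloxy)-5-(but-2-ynoyloxy)-3-formyl-6-methylbenzoate A9. In the forward direction cycloaddition and loss of methanol would give benzyl 2,4-bis(benzyloxy)-3-formyl-5-[(2-hydroxy-4-methoxy-6-methylbenzoyl)oxy]-6-methylbenzoate A7.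
- Merits: the depside oxygen–acyl bond is made on a small acyl group, so no esterification between two crowded arenes is needed; the regiochemistry of this diene with ynoates is dependable and gives the 2-hydroxy-4-methoxy-6-methyl pattern directly.
- Weak points: the ring-forming step is spent on ring A, which is two steps from 13. A9 presupposes the complete hexasubstituted ring B, so the hard half remains unsolved. The diene is a silyl ketene acetal that should add to the ring B formyl group and may attack the activated aryl ester. A β-methyl ynoate is a sluggish dienophile. A7 still lacks the ring A formyl group, which would have to be placed between two free positions in the presence of three benzyl groups.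
- Comparison: this road is better in avoiding the hindered acylation of step 11. The chosen plan instead puts its key step on ring B, where the difficulty lies, and takes ring A from 13 by routine chemistry.

Key step: step 5

## Route

Step 1
Reactants: 1 diisopropyl squarate
Product: 3 3-isopropoxycyclobut-3-ene-1,2-dione, via 4-hydroxy-2,3-diisopropoxycyclobut-2-en-1-one 2 (not isolated)
Conditions: LiAlH(OtBu)3, THF, −78 to −20 °C; then conc. aq. HCl, CH2Cl2, rt
Reagents that add atoms: water, O (oxygen of the new carbonyl group)
Why: Mono-reduction of a squaric ester by a bulky alkoxyaluminium hydride stops at carbinol 2; acid then ionises the allylic hydroxyl to an alkoxy-stabilised cyclobutenyl cation, water adds at the alkoxy-bearing terminus and isopropanol is expelled (1,3-carbonyl transposition), the standard entry to 3-alkoxycyclobutenediones.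

Step 2
Reactants: 4 tert-butyl but-2-ynoate
Product: 5 tert-butyl (E)-3-(tributylstannyl)but-2-enoate
Conditions: Bu3SnH, LiN(iPr)2, THF, 0 °C; CuBr·SMe2, −78 °C; then 4, MeOH, −78 °C
Reagents that add atoms: tributyltin hydride, CCCC[SnH](CCCC)CCCC (delivered as the stannylcopper reagent)
Why: Syn stannylcupration of an ynoate under kinetic conditions (low temperature, proton source present) puts tin on C3 and hydrogen on C2 on the same side, so tin ends trans to the ester: the E isomer.

Step 3
Reactants: 5 tert-butyl (E)-3-(tributylstannyl)but-2-enoate
Product: 6 tert-butyl (E)-3-iodobut-2-enoate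
Conditions: I2, CH2Cl2, 0 °C
Reagents that add atoms: iodine, II
Why: Iododestannylation is an ipso substitution at the alkenyl carbon and proceeds with retention of the alkene geometry.

Step 4
Reactants: 6 tert-butyl (E)-3-iodobut-2-enoate; 3 3-isopropoxycyclobut-3-ene-1,2-dione
Product: 8 tert-butyl (E)-3-(1-hydroxy-2-isopropoxy-4-oxocyclobut-2-en-1-yl)but-2-enoate (racemic), via alkenylmagnesium chloride 7 (not isolated)
Conditions: iPrMgCl·LiCl, THF, −40 °C; then 3, −78 °C; aq. NH4Cl
Reagents that add atoms: none
Why: Iodine–magnesium exchange of an alkenyl iodide activated by an ester proceeds at low temperature with retention and spares a tert-butyl ester; 7 then adds 1,2 to the carbonyl beside the alkoxy carbon of 3, because the other carbonyl is a deactivated vinylogous ester. The E geometry holds alkoxide and ester apart so no butenolide can form, and the carbinol centre is formed racemic and is erased in step 5.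

Step 5
Reactants: 8 tert-butyl (E)-3-(1-hydroxy-2-isopropoxy-4-oxocyclobut-2-en-1-yl)but-2-enoate
Product: 11 tert-butyl 2,5-dihydroxy-4-isopropoxy-6-methylbenzoate, via dienylketene 9 (not isolated), via cyclohexadienone 10 (not isolated)
Conditions: toluene (degassed), 110 °C, Ar; work-up with aq. Na2S2O4
Reagents that add atoms: none
Why: This is the Moore rearrangement of a 4-alkenyl-4-hydroxycyclobutenone, an established route to hydroquinones. Heating breaks the bond between the carbonyl carbon and the carbinol carbon by thermal conrotatory 4π electrocyclic opening to dienylketene 9; the donor hydroxyl rotates outward (torquoselectivity of donor substituents), which places the butenoate unit cis to the ketene. Ring B then closes by thermal disrotatory 6π electrocyclization between the ketene carbon (future C2) and the enoate α-carbon (future C1) to give dienone 10, and enolization, driven by aromatization, gives 11. The E enoate puts hydrogen and not the ester on the inside of the closing triene and keeps the ester away from the carbinol oxygen, so neither steric retardation nor lactonization should intervene. No stereocentre survives, since the carbinol centre of 8 and the sp3 carbon of 10 both become arene carbons. Regiochemistry needs no selection because each ring carbon brings its substituent from 8: alkoxy carbon to C4, carbinol carbon to C5, ring CH to C3, ketene carbon to C2, butenoate carbons to C6 and C1. Exclusion of oxygen and a dithionite wash keep the electron-rich hydroquinone from passing to the quinone.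

Step 6
Reactants: 11 tert-butyl 2,5-dihydroxy-4-isopropoxy-6-methylbenzoate
Product: 12 tert-butyl 3-formyl-2,5-dihydroxy-4-isopropoxy-6-methylbenzoate
Conditions: MgCl2, Et3N, (CH2O)n, MeCN, reflux, Ar; aq. HCl, Na2S2O4
Reagents that add atoms: paraformaldehyde (as formaldehyde), C=O
Why: Casnati–Skattebøl ortho-formylation: the magnesium phenoxide of the C2 hydroxyl binds formaldehyde and delivers it to C3, the only free ring position, and a second formaldehyde oxidises the benzylic alkoxide by hydride transfer to give the salicylaldehyde. The C5 phenoxide has no free ortho position, and the tert-butyl ester and isopropyl ether are inert to these mildly basic conditions.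

Step 7
Reactants: 13 methyl orsellinate (methyl 2,4-dihydroxy-6-methylbenzoate)
Product: 14 methyl 2-hydroxy-4-methoxy-6-methylbenzoate
Conditions: MeI (1.05 equiv), K2CO3, acetone, reflux
Reagents that add atoms: iodomethane, CI
Why: Williamson etherification; the 4-hydroxyl is the unchelated and more acidic phenol, while the 2-hydroxyl is hydrogen-bonded to the ester and is left alone.

Step 8
Reactants: 14 methyl 2-hydroxy-4-methoxy-6-methylbenzoate
Product: 15 methyl 3-formyl-2-hydroxy-4-methoxy-6-methylbenzoate
Conditions: Cl2CHOMe, TiCl4, CH2Cl2, −10 to 0 °C; then ice, aq. HCl
Reagents that add atoms: dichloromethyl methyl ether, COC(Cl)Cl (formyl carbon); water, O (formyl oxygen, on hydrolysis)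
Why: Rieche formylation; the titanium phenoxide directs the electrophile to the ortho position C3, which is also ortho to the methoxy group and para to the methyl group. Any C5 isomer would be removed at this early stage by crystallisation.

Step 9
Reactants: 15 methyl 3-formyl-2-hydroxy-4-methoxy-6-methylbenzoate
Product: 16 methyl 2-(benzyloxy)-3-formyl-4-methoxy-6-methylbenzoate
Conditions: BnBr, K2CO3, DMF, 60 °C
Reagents that add atoms: benzyl bromide, BrCc1ccccc1
Why: Williamson benzylation; in a dipolar aprotic solvent with a reactive benzylic halide even this chelated, flanked phenoxide is alkylated, and nothing else in 15 is nucleophilic.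

Step 10
Reactants: 16 methyl 2-(benzyloxy)-3-formyl-4-methoxy-6-methylbenzoate
Product: 17 2-(benzyloxy)-3-formyl-4-methoxy-6-methylbenzoic acid
Conditions: KOH, DMSO/H2O, 80 °C; then aq. HCl, 0 °C
Reagents that add atoms: potassium hydroxide, [K+].[OH-] (one carboxyl oxygen)
Why: Poorly solvated hydroxide in aqueous DMSO saponifies 2,6-disubstituted benzoates that resist ordinary conditions. The aldehyde is not enolisable and is shielded by two ortho alkoxy groups, so disproportionation should be slow, and the benzyl ether is stable to base.

Step 11
Reactants: 17 2-(benzyloxy)-3-formyl-4-methoxy-6-methylbenzoic acid; 12 tert-butyl 3-formyl-2,5-dihydroxy-4-isopropoxy-6-methylbenzoate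
Product: 19 tert-butyl 5-{[2-(benzyloxy)-3-formyl-4-methoxy-6-methylbenzoyl]oxy}-3-formyl-2-hydroxy-4-isopropoxy-6-methylbenzoate, via acid chloride 18 (not isolated)
Conditions: (COCl)2, cat. DMF, CH2Cl2, 0 °C to rt; evaporate; then 12, pyridine, cat. DMAP, CH2Cl2, 0 °C to rt, Ar
Reagents that add atoms: none
Why: Acid chloride formation followed by DMAP-catalysed acylation of a phenol, the classical depside esterification with a protected acid chloride. The C2 hydroxyl of 12 is hydrogen-bonded to both the ester and the formyl group and is flanked by them, so the acylpyridinium ion is taken up by the C5 hydroxyl, and the weak base leaves the tert-butyl ester and both aldehydes untouched.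

Step 12
Reactants: 19 tert-butyl 5-{[2-(benzyloxy)-3-formyl-4-methoxy-6-methylbenzoyl]oxy}-3-formyl-2-hydroxy-4-isopropoxy-6-methylbenzoate
Product: 20 3-formyl-5-[(3-formyl-2-hydroxy-4-methoxy-6-methylbenzoyl)oxy]-2,4-dihydroxy-6-methylbenzoic acid
Conditions: BCl3 (excess), C6HMe5, CH2Cl2, −78 to 0 °C; then H2O, 0 °C
Reagents that add atoms: none
Why: Lewis acid dealkylation: BCl3 bound to the neighbouring carbonyl oxygens cleaves the benzyl ether (cation trapped by pentamethylbenzene), the isopropyl aryl ether and the tert-butyl ester, all through stabilised cationic alkyl fragments, while the methyl ether reacts far more slowly. Once the ring A phenol is bound to boron and chelated to the formyl oxygen, the flanking methoxy group is no longer activated, and the aryl ester and aldehydes survive the low temperature.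

## Compound list

1 | diisopropyl squarate | CC(C)OC1=C(OC(C)C)C(=O)C1=O | starting material
2 | 4-hydroxy-2,3-diisopropoxycyclobut-2-en-1-one (racemic) | CC(C)OC1=C(OC(C)C)C(O)C1=O | intermediate (not isolated)
3 | 3-isopropoxycyclobut-3-ene-1,2-dione | CC(C)OC1=CC(=O)C1=O | intermediate
4 | tert-butyl but-2-ynoate | CC#CC(=O)OC(C)(C)C | starting material
5 | tert-butyl (E)-3-(tributylstannyl)but-2-enoate | CCCC[Sn](CCCC)(CCCC)/C(C)=C/C(=O)OC(C)(C)C | intermediate
6 | tert-butyl (E)-3-iodobut-2-enoate | I/C(C)=C/C(=O)OC(C)(C)C | intermediate
7 | tert-butyl (E)-3-(chloromagnesio)but-2-enoate (LiCl complex) | Cl[Mg]/C(C)=C/C(=O)OC(C)(C)C | intermediate (not isolated)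
8 | tert-butyl (E)-3-(1-hydroxy-2-isopropoxy-4-oxocyclobut-2-en-1-yl)but-2-enoate (racemic) | CC(C)OC1=CC(=O)C1(O)/C(C)=C/C(=O)OC(C)(C)C | intermediate
9 | tert-butyl (2E,4Z)-4-hydroxy-5-isopropoxy-3-methyl-7-oxohepta-2,4,6-trienoate (dienylketene) | O=C=C/C(OC(C)C)=C(/O)\C(C)=C\C(=O)OC(C)(C)C | intermediate (not isolated)
10 | tert-butyl 3-hydroxy-4-isopropoxy-2-methyl-6-oxocyclohexa-2,4-diene-1-carboxylate (racemic) | O=C1C=C(OC(C)C)C(O)=C(C)C1C(=O)OC(C)(C)C | intermediate (not isolated)
11 | tert-butyl 2,5-dihydroxy-4-isopropoxy-6-methylbenzoate | CC(C)Oc1cc(O)c(C(=O)OC(C)(C)C)c(C)c1O | intermediate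
12 | tert-butyl 3-formyl-2,5-dihydroxy-4-isopropoxy-6-methylbenzoate | CC(C)Oc1c(C=O)c(O)c(C(=O)OC(C)(C)C)c(C)c1O | intermediate
13 | methyl orsellinate (methyl 2,4-dihydroxy-6-methylbenzoate) | COC(=O)c1c(C)cc(O)cc1O | starting material
14 | methyl 2-hydroxy-4-methoxy-6-methylbenzoate | COC(=O)c1c(C)cc(OC)cc1O | intermediate
15 | methyl 3-formyl-2-hydroxy-4-methoxy-6-methylbenzoate | COC(=O)c1c(C)cc(OC)c(C=O)c1O | intermediate
16 | methyl 2-(benzyloxy)-3-formyl-4-methoxy-6-methylbenzoate | COC(=O)c1c(C)cc(OC)c(C=O)c1OCc1ccccc1 | intermediate
17 | 2-(benzyloxy)-3-formyl-4-methoxy-6-methylbenzoic acid | COc1cc(C)c(C(=O)O)c(OCc2ccccc2)c1C=O | intermediate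
18 | 2-(benzyloxy)-3-formyl-4-methoxy-6-methylbenzoyl chloride | COc1cc(C)c(C(=O)Cl)c(OCc2ccccc2)c1C=O | intermediate (not isolated)
19 | tert-butyl 5-{[2-(benzyloxy)-3-formyl-4-methoxy-6-methylbenzoyl]oxy}-3-formyl-2-hydroxy-4-isopropoxy-6-methylbenzoate | COc1cc(C)c(C(=O)Oc2c(C)c(C(=O)OC(C)(C)C)c(O)c(C=O)c2OC(C)C)c(OCc2ccccc2)c1C=O | intermediate
20 | 3-formyl-5-[(3-formyl-2-hydroxy-4-methoxy-6-methylbenzoyl)oxy]-2,4-dihydroxy-6-methylbenzoic acid | COc1cc(C)c(C(=O)Oc2c(C)c(C(=O)O)c(O)c(C=O)c2O)c(O)c1C=O | target

## Step count and risk

Total step count: 12. Longest linear sequence: 7 steps (steps 2, 3, 4, 5, 6, 11, 12, from 4 to 20). The ring A branch (steps 7 to 10) and step 1 converge on it.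

**Step 5 (key step).** The most likely failures are partial air oxidation of the hydroquinone during isolation, and a slow 6π closure caused by the electron-poor alkene terminus. A slow closure gives the ketene time to dimerise or, after inward rotation of the hydroxyl, to lactonise. Fallback, from 8 back to 11:
- The carbinol is silylated (Et3SiOTf, 2,6-lutidine, CH2Cl2, −78 °C) to tert-butyl (E)-3-[2-isopropoxy-4-oxo-1-(triethylsilyloxy)cyclobut-2-en-1-yl]but-2-enoate F1.
- Thermolysis of F1 in toluene, the known variant of the same rearrangement with a 4-silyloxy group, cannot lactonise and gives the mono-protected, less oxidisable tert-butyl 2-hydroxy-4-isopropoxy-6-methyl-5-(triethylsilyloxy)benzoate F2.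
- Buffered Bu4NF (AcOH, THF, 0 °C) releases 11 immediately before step 6.

**Step 4.** The most likely failures are a slow halogen–magnesium exchange, because the E iodide has no ester chelation to assist it, and addition–elimination of the isopropyl group at the β-carbon of 6. Conjugate addition to the ring CH of 3 is a further possibility. Fallback, from 6 and 3 directly to 8: a Nozaki–Hiyama–Kishi coupling (CrCl2, catalytic NiCl2, DMF, rt). The alkenylchromium species forms with retention, tolerates esters and should choose the most electrophilic carbonyl of the strained dione. No new compound arises.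

**Step 6.** The most likely failure is slow C–C bond formation at a position flanked by the isopropoxy group on a phenoxide chelated to the ester. The long heating would then favour oxidation of the hydroquinone dianion and benzylic methoxymethyl by-products. Fallback, from 11 (with 18) to 20:
- The order is reversed: 11 is acylated first with 18 under the conditions of step 11 to give tert-butyl 5-{[2-(benzyloxy)-3-formyl-4-methoxy-6-methylbenzoyl]oxy}-2-hydroxy-4-isopropoxy-6-methylbenzoate F3, which contains no hydroquinone.
- F3 is formylated electrophilically (Cl2CHOMe, TiCl4, CH2Cl2, 0 °C) at ring B C3, the single free position of the only activated ring.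
- TiCl4 is expected to cleave the tert-butyl ester at the same time, giving 5-{[2-(benzyloxy)-3-formyl-4-methoxy-6-methylbenzoyl]oxy}-3-formyl-2-hydroxy-4-isopropoxy-6-methylbenzoic acid F4.
- The BCl3 conditions of step 12 convert F4 into 20. Any further ether cleavage by TiCl4 only anticipates that step.

**Step 11.** The most likely failure is sluggish acyl transfer between two doubly ortho-substituted partners. That would let acylation at the chelated C2 hydroxyl, double acylation or oxidation of 12 compete. Fallback, from 15 and 12 to 20:
- The methyl ester of 15 is cleaved in cold concentrated H2SO4 (acylium pathway, suited to 2,6-disubstituted benzoates) to 3-formyl-2-hydroxy-4-methoxy-6-methylbenzoic acid F5.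
- F5 and 12 are condensed with (CF3CO)2O in toluene at rt through the mixed anhydride, an established way to hindered depsides that leaves chelated hydroxyls free. This gives tert-butyl 3-formyl-5-[(3-formyl-2-hydroxy-4-methoxy-6-methylbenzoyl)oxy]-2-hydroxy-4-isopropoxy-6-methylbenzoate F6. The tert-butyl ester is expected to survive the dilute CF3CO2H formed.
- BCl3 (CH2Cl2, −78 to 0 °C, no scavenger needed) then gives 20.

**Step 12.** The most likely failures are over-reaction (cleavage of the ring A methyl ether beside the formyl group, or of the depside ester, before the tert-butyl ester has gone), ring alkylation by the liberated cations, and decarboxylation if the acidic mixture warms. Fallback, from 19 to 20, in two graded stages: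
- CF3CO2H with C6HMe5 in CH2Cl2 at rt removes by protonolysis the tert-butyl ester and the activated benzyl ether, but not the isopropyl or methyl ether. This gives 3-formyl-5-[(3-formyl-2-hydroxy-4-methoxy-6-methylbenzoyl)oxy]-2-hydroxy-4-isopropoxy-6-methylbenzoic acid F7.
- A small excess of BCl3 at −78 °C then cleaves only the isopropyl ether, the ring A phenol being bound to boron before any ether is attacked, and gives 20.

## Further compounds

F1 | step 5 | tert-butyl (E)-3-[2-isopropoxy-4-oxo-1-(triethylsilyloxy)cyclobut-2-en-1-yl]but-2-enoate (racemic) | CC[Si](CC)(CC)OC1(/C(C)=C/C(=O)OC(C)(C)C)C(=O)C=C1OC(C)C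
F2 | step 5 | tert-butyl 2-hydroxy-4-isopropoxy-6-methyl-5-(triethylsilyloxy)benzoate | CC[Si](CC)(CC)Oc1c(C)c(C(=O)OC(C)(C)C)c(O)cc1OC(C)C
F0 | step 4 | none | none
F3 | step 6 | tert-butyl 5-{[2-(benzyloxy)-3-formyl-4-methoxy-6-methylbenzoyl]oxy}-2-hydroxy-4-isopropoxy-6-methylbenzoate | COc1cc(C)c(C(=O)Oc2c(C)c(C(=O)OC(C)(C)C)c(O)cc2OC(C)C)c(OCc2ccccc2)c1C=O
F4 | step 6 | 5-{[2-(benzyloxy)-3-formyl-4-methoxy-6-methylbenzoyl]oxy}-3-formyl-2-hydroxy-4-isopropoxy-6-methylbenzoic acid | COc1cc(C)c(C(=O)Oc2c(C)c(C(=O)O)c(O)c(C=O)c2OC(C)C)c(OCc2ccccc2)c1C=O
F5 | step 11 | 3-formyl-2-hydroxy-4-methoxy-6-methylbenzoic acid | COc1cc(C)c(C(=O)O)c(O)c1C=O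
F6 | step 11 | tert-butyl 3-formyl-5-[(3-formyl-2-hydroxy-4-methoxy-6-methylbenzoyl)oxy]-2-hydroxy-4-isopropoxy-6-methylbenzoate | COc1cc(C)c(C(=O)Oc2c(C)c(C(=O)OC(C)(C)C)c(O)c(C=O)c2OC(C)C)c(O)c1C=O
F7 | step 12 | 3-formyl-5-[(3-formyl-2-hydroxy-4-methoxy-6-methylbenzoyl)oxy]-2-hydroxy-4-isopropoxy-6-methylbenzoic acid | COc1cc(C)c(C(=O)Oc2c(C)c(C(=O)O)c(O)c(C=O)c2OC(C)C)c(O)c1C=O
A1 | alternative 1 | benzyl ester of the target | COc1cc(C)c(C(=O)Oc2c(C)c(C(=O)OCc3ccccc3)c(O)c(C=O)c2O)c(O)c1C=O
A2 | alternative 1 | benzyl 2,4-dihydroxy-5-[(2-hydroxy-4-methoxy-6-methylbenzoyl)oxy]-6-methylbenzoate | COc1cc(C)c(C(=O)Oc2c(C)c(C(=O)OCc3ccccc3)c(O)cc2O)c(O)c1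
A3 | alternative 1 | benzyl 2,4,5-trihydroxy-6-methylbenzoate | Cc1c(O)c(O)cc(O)c1C(=O)OCc1ccccc1
A4 | alternative 2 | tert-butyl 5-(benzyloxy)-6-methyl-2,4-dioxocyclohexane-1-carboxylate (diastereomer mixture) | CC1C(OCc2ccccc2)C(=O)CC(=O)C1C(=O)OC(C)(C)C
A5 | alternative 2 | 3-(benzyloxy)pent-3-en-2-one | CC=C(OCc1ccccc1)C(C)=O
A6 | alternative 2 | tert-butyl methyl malonate | COC(=O)CC(=O)OC(C)(C)C
A7 | alternative 3 | benzyl 2,4-bis(benzyloxy)-3-formyl-5-[(2-hydroxy-4-methoxy-6-methylbenzoyl)oxy]-6-methylbenzoate | COc1cc(C)c(C(=O)Oc2c(C)c(C(=O)OCc3ccccc3)c(OCc3ccccc3)c(C=O)c2OCc2ccccc2)c(O)c1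
A8 | alternative 3 | 1,3-dimethoxy-1-(trimethylsilyloxy)buta-1,3-diene (Brassard diene) | COC(=C)C=C(OC)O[Si](C)(C)C
A9 | alternative 3 | benzyl 2,4-bis(benzyloxy)-5-(but-2-ynoyloxy)-3-formyl-6-methylbenzoate | CC#CC(=O)Oc1c(C)c(C(=O)OCc2ccccc2)c(OCc2ccccc2)c(C=O)c1OCc1ccccc1
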